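**Retrosynthetic overview**
1. The side-chain tertiary alcohol comes from Markovnikov hydration of an 8-prenyl group (last step); the 5-OH comes from a 5-OMe by demethylation directed by the peri C4=O.
2. The C ring (O1–C2–C3–C4–C4a–C8a) comes from a two-atom ring expansion of (4S)-4-phenyloxetan-2-one: the arene edge C4a–C8a is inserted into the lactone acyl–oxygen bond (C4a–Li attacks the lactone carbonyl, the freed C2–O⁻ then displaces F at C8a).
3. Enabling feature: O1–C2(Ph)–C3–C4(=O) is an opened β-lactone whose two ends sit on the neighbouring A-ring carbons C8a and C4a. The C4 ketone formed first lies ortho to C8a–F and activates it, and C2 keeps all four of its bonds, so (S) is bought, not made.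
4. The A-ring piece comes from symmetric 1-fluoro-3,5-dimethoxybenzene: both F/OMe-flanked positions are brominated, one Br becomes the prenyl group (C8), the other the lithium (C4a).
5. Ring order: A ring bought → four-membered lactone ring closed → enlarged to the six-membered C ring.

Key step: step 4

Assumption: compounds 1, 3 and 7 are taken as purchased (7 as the single (S) enantiomer); the organometallic steps are run under argon in dry solvents.

Step 1
Reactants: 1 1-fluoro-3,5-dimethoxybenzene
Product: 2 2,4-dibromo-3-fluoro-1,5-dimethoxybenzene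
Conditions: NBS (2.05 equiv), MeCN, 0 °C → rt
Reagents that add atoms: N-bromosuccinimide, O=C1CCC(=O)N1Br
Why: Electrophilic aromatic bromination should go twice to the positions flanked by F and OMe, each ortho to one and para to the other methoxy group and less hindered than the position between the two methoxy groups, as is usual for 5-substituted resorcinol dimethyl ethers.

Step 2
Reactants: 2 2,4-dibromo-3-fluoro-1,5-dimethoxybenzene; 3 1-bromo-3-methylbut-2-ene (prenyl bromide)
Product: 6 2-bromo-3-fluoro-1,5-dimethoxy-4-(3-methylbut-2-en-1-yl)benzene, via aryllithium 4 (not isolated), via arylcopper 5 (not isolated)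
Conditions: n-BuLi (1.0 equiv), THF, −78 °C; CuBr·SMe2 (1.0 equiv), −78 °C; 3, −78 → −20 °C
Reagents that add atoms: none
Why: Bromine–lithium exchange at one of two equivalent C–Br bonds (a second exchange on the aryl anion is disfavoured), transmetalation to the arylcopper, which resists loss of LiF, and allylic substitution at the primary carbon of prenyl bromide should give the linear prenyl arene; no stereocenter is formed.

Step 3
Reactants: 7 (3S)-3-hydroxy-3-phenylpropanoic acid
Product: 8 (4S)-4-phenyloxetan-2-one
Conditions: PhSO2Cl (2 equiv), pyridine, 0–5 °C; cold aqueous work-up, used at once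
Reagents that add atoms: none
Why: β-Lactonization by carboxyl activation (mixed sulfonic anhydride) and 4-exo-trig attack of the C3 hydroxyl; the C–O bond at the stereocenter is not broken, so (S) is retained.

Step 4
Reactants: 6 2-bromo-3-fluoro-1,5-dimethoxy-4-(3-methylbut-2-en-1-yl)benzene; 8 (4S)-4-phenyloxetan-2-one
Product: 11 (2S)-5,7-dimethoxy-8-(3-methylbut-2-en-1-yl)-2-phenyl-2,3-dihydro-4H-chromen-4-one, via aryllithium 9 (not isolated), via lithium aldolate 10 (not isolated)
Conditions: n-BuLi (1.0 equiv), THF, −78 °C; 8 (1.1 equiv), −78 °C; DMPU (4 equiv), −78 → 0 °C; aq. NH4Cl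
Reagents that add atoms: none
Why: Proposed new method: aryllithium 9 is expected to add to the strained carbonyl of 8 with acyl–oxygen cleavage (the known opening of β-lactones by organolithiums to β-hydroxy ketones), and the C2 alkoxide thus set free in 10 should displace fluoride at C8a, which the new ortho ketone activates, so that C4a and C8a end up inserted into the O1–C4 bond and the four-membered ring becomes the six-membered ring in one flask. The closest known reaction types are the aryne insertion into the N–C(O) bond of β-lactams, which gives 2,3-dihydroquinolin-4-ones, and the acylation/SNAr closures of 2-fluoroaryl ketones to chromones and xanthones. The single ring closure is an intramolecular SNAr: addition of the alkoxide to C8a through a six-membered transition state (Meisenheimer adduct stabilised by the C4 carbonyl), then loss of fluoride. No stereocenter is created, because C2 is the lactone carbon C4 and none of its four bonds is broken, so the (S) configuration of 8 is carried over unchanged. The step needs attack at the acyl and not the benzylic carbon of the lactone (hard aryllithium at −78 °C), substitution of fluoride and not of the 5-methoxy group (only C8a carries the far better SNAr leaving group) and ring closure faster than retro-aldol cleavage or β-elimination of 10, for which the cation-solvating DMPU, the low temperature and the absence of excess base are chosen.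

Step 5
Reactants: 11 (2S)-5,7-dimethoxy-8-(3-methylbut-2-en-1-yl)-2-phenyl-2,3-dihydro-4H-chromen-4-one
Product: 12 (2S)-5-hydroxy-7-methoxy-8-(3-methylbut-2-en-1-yl)-2-phenyl-2,3-dihydro-4H-chromen-4-one
Conditions: MgI2·OEt2 (3 equiv), THF, 60 °C; aqueous work-up
Reagents that add atoms: none
Why: Chelation-controlled O-demethylation: Mg(II) bound between C4=O and the peri 5-methoxy oxygen lets iodide remove only that methyl group by SN2, a reagent known to spare the prenyl group in 8-prenyl-5-methoxyflavanones, while 7-OMe and C2 are not touched.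

Step 6
Reactants: 12 (2S)-5-hydroxy-7-methoxy-8-(3-methylbut-2-en-1-yl)-2-phenyl-2,3-dihydro-4H-chromen-4-one
Product: 13 (2S)-5-hydroxy-8-(3-hydroxy-3-methylbutyl)-7-methoxy-2-phenyl-2,3-dihydro-4H-chromen-4-one
Conditions: Co(acac)2 (20 mol %), PhSiH3 (2.5 equiv), O2 (1 atm), THF/i-PrOH, rt
Reagents that add atoms: dioxygen, O=O
Why: Mukaiyama hydration (hydrogen atom transfer from a cobalt hydride to the trisubstituted alkene, trapping of the tertiary radical by O2) should be Markovnikov-selective and leave ketone, chelated phenol and C2 unchanged.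

**Compound list**
1 | 1-fluoro-3,5-dimethoxybenzene | COc1cc(F)cc(OC)c1 | starting material
2 | 2,4-dibromo-3-fluoro-1,5-dimethoxybenzene | COc1cc(OC)c(Br)c(F)c1Br | intermediate
3 | 1-bromo-3-methylbut-2-ene (prenyl bromide) | CC(C)=CCBr | starting material
4 | (3-bromo-2-fluoro-4,6-dimethoxyphenyl)lithium | [Li]c1c(F)c(Br)c(OC)cc1OC | intermediate
5 | (3-bromo-2-fluoro-4,6-dimethoxyphenyl)copper | [Cu]c1c(F)c(Br)c(OC)cc1OC | intermediate
6 | 2-bromo-3-fluoro-1,5-dimethoxy-4-(3-methylbut-2-en-1-yl)benzene | COc1cc(OC)c(CC=C(C)C)c(F)c1Br | intermediate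
7 | (3S)-3-hydroxy-3-phenylpropanoic acid | OC(=O)C[C@H](O)c1ccccc1 | starting material
8 | (4S)-4-phenyloxetan-2-one | O=C1C[C@@H](c2ccccc2)O1 | intermediate
9 | [2-fluoro-4,6-dimethoxy-3-(3-methylbut-2-en-1-yl)phenyl]lithium | [Li]c1c(F)c(CC=C(C)C)c(OC)cc1OC | intermediate
10 | lithium (1S)-3-[2-fluoro-4,6-dimethoxy-3-(3-methylbut-2-en-1-yl)phenyl]-3-oxo-1-phenylpropan-1-olate | [Li]O[C@@H](CC(=O)c1c(F)c(CC=C(C)C)c(OC)cc1OC)c1ccccc1 | intermediate
11 | (2S)-5,7-dimethoxy-8-(3-methylbut-2-en-1-yl)-2-phenyl-2,3-dihydro-4H-chromen-4-one | COc1cc(OC)c2c(c1CC=C(C)C)O[C@H](c1ccccc1)CC2=O | intermediate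
12 | (2S)-5-hydroxy-7-methoxy-8-(3-methylbut-2-en-1-yl)-2-phenyl-2,3-dihydro-4H-chromen-4-one | COc1cc(O)c2c(c1CC=C(C)C)O[C@H](c1ccccc1)CC2=O | intermediate
13 | (2S)-5-hydroxy-8-(3-hydroxy-3-methylbutyl)-7-methoxy-2-phenyl-2,3-dihydro-4H-chromen-4-one | COc1cc(O)c2c(c1CCC(C)(C)O)O[C@H](c1ccccc1)CC2=O | target

**Step count**
Total steps: 6. Longest linear sequence: 5 steps (1 → 2 → 6 → 11 → 12 → 13, steps 1, 2, 4, 5 and 6); step 3 is the side branch to the lactone.

**Steps most likely to fail**

Step 4 (proposed new method). The ring-closing substitution at C8a may be slower than retro-aldol cleavage or β-elimination of the lithium aldolate. That would cost material and, if the aldol re-forms, configurational purity. The ortho-fluoro aryllithium may also lose LiF before it is acylated. The fallback gives up the ring expansion and uses known chemistry in the opposite bond order. It sets out from prenyl bromide 3, which ortho-C-alkylates the sodium salt of purchased 3,5-dimethoxyphenol (NaH, toluene) to 3,5-dimethoxy-2-(3-methylbut-2-en-1-yl)phenol F1. Mitsunobu etherification of this phenol with purchased ethyl (R)-3-hydroxy-3-phenylpropanoate (PPh3, DIAD, THF) inverts the carbinol carbon and should give ethyl (3S)-3-[3,5-dimethoxy-2-(3-methylbut-2-en-1-yl)phenoxy]-3-phenylpropanoate F2. Saponification (LiOH, THF/H2O, 0 °C) gives (3S)-3-[3,5-dimethoxy-2-(3-methylbut-2-en-1-yl)phenoxy]-3-phenylpropanoic acid F3. Intramolecular Friedel–Crafts acylation through the mixed trifluoroacetic anhydride (TFAA, CH2Cl2, 0 °C) at the only free position ortho to the ether oxygen closes the ring and comes back to the route at 11.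

Step 3. The activated hydroxy acid may oligomerise, and the 4-aryl-β-lactone may lose CO2 during formation or isolation. The fallback sets out from 7. Steglich-type thioesterification (PhSH, DCC, cat. DMAP, CH2Cl2, 0 °C) gives the isolable S-phenyl (3S)-3-hydroxy-3-phenylpropanethioate F4. Thiophile-promoted ring closure under neutral conditions (Hg(O2CCF3)2, Na2HPO4, MeCN, rt) comes back to the route at 8, again without touching the C–O bond of the stereocenter.

Step 2. The ortho-fluoro aryllithium may eliminate LiF (aryne formation) before transmetalation, and allylic substitution may occur with transposition (SN2′) to the 1,1-dimethylallyl isomer. The fallback avoids organolithium chemistry. It sets out from 1. Iodination (NIS, 1 equiv, cat. TFA, MeCN) gives 1-fluoro-2-iodo-3,5-dimethoxybenzene F5. Bromination of the remaining F/OMe-flanked position (NBS, MeCN) gives 2-bromo-3-fluoro-4-iodo-1,5-dimethoxybenzene F6. A Stille coupling that is chemoselective for the C–I bond, with tributyl(3-methylbut-2-en-1-yl)stannane (Pd(PPh3)4, CuI, DMF, 60 °C), comes back to the route at 6.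

**Further compounds**
F1 | step 4 | 3,5-dimethoxy-2-(3-methylbut-2-en-1-yl)phenol | COc1cc(OC)c(CC=C(C)C)c(O)c1
F2 | step 4 | ethyl (3S)-3-[3,5-dimethoxy-2-(3-methylbut-2-en-1-yl)phenoxy]-3-phenylpropanoate | CCOC(=O)C[C@H](Oc1cc(OC)cc(OC)c1CC=C(C)C)c1ccccc1
F3 | step 4 | (3S)-3-[3,5-dimethoxy-2-(3-methylbut-2-en-1-yl)phenoxy]-3-phenylpropanoic acid | OC(=O)C[C@H](Oc1cc(OC)cc(OC)c1CC=C(C)C)c1ccccc1
F4 | step 3 | S-phenyl (3S)-3-hydroxy-3-phenylpropanethioate | O=C(C[C@H](O)c1ccccc1)Sc1ccccc1
F5 | step 2 | 1-fluoro-2-iodo-3,5-dimethoxybenzene | COc1cc(F)c(I)c(OC)c1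
F6 | step 2 | 2-bromo-3-fluoro-4-iodo-1,5-dimethoxybenzene | COc1cc(OC)c(I)c(F)c1Br
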